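**Retrosynthetic overview**
1. Putraflavone ⇒ cut the C3′–C8″ biaryl bond. It joins two phenol ortho-carbons that are both natively nucleophilic, so acacetin keeps its normal polarity (C8 nucleophile) and ring B of genkwanin is inverted into a C3′ electrophile.
2. The inverted partner is an aromatic enolonium (2-oxidophenyl cation) equivalent, the inner salt 3′-(mesityliodonio)genkwanin-4′-olate, which is reacted with unprotected acacetin without metal or base.
3. Inner salt ⇒ genkwanin + MesI(OAc)2 (phenoxide-directed ortho C–H iodanylation); genkwanin ⇒ apigenin (7-O-methylation).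
4. Ring order: no ring is built. All six rings arrive intact in apigenin and acacetin, and the inter-flavone bond is made last.

Assumption: the target has no stereocentre and its SMILES fixes no axial configuration, so it is made as the single achiral compound drawn; apigenin, acacetin and MesI(OAc)2 are taken as purchasable.

**Step 1**
Reactants: 1 apigenin
Product: 2 genkwanin (7-O-methylapigenin)
Conditions: MeI (1.05 equiv), K2CO3 (1.0 equiv), DMF, 25 °C, 16 h
Reagents that add atoms: iodomethane, CI
Why: Williamson ether synthesis in which the 7-OH, a vinylogous acid para to the C4 carbonyl (pKa about 7), is ionised by one equivalent of weak base ahead of 4′-OH while the chelated 5-OH stays protonated, so the 7-methyl ether forms selectively; no stereocentre is formed.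

**Step 2**
Reactants: 2 genkwanin
Product: 3 3′-(mesityliodonio)genkwanin-4′-olate (inner salt)
Conditions: MesI(OAc)2 (1.05 equiv), K2CO3 (1.0 equiv), MeCN/H2O 4:1, 0 °C, 2 h, dark; filter the precipitated inner salt
Reagents that add atoms: (diacetoxyiodo)mesitylene, CC(=O)OI(OC(C)=O)c1c(C)cc(C)cc1C
Why: Aryliodonium phenolate (phenol iodonium ylide) formation, a known reaction of ArI(OAc)2 with phenoxides bearing a para electron-withdrawing group: the only ionised oxygen, O4′, exchanges onto trivalent iodine and the aryl-λ3-iodanyl group is delivered to the adjacent carbon (C3′ and C5′ are equivalent), while the neutral, chelated ring A is not attacked by the unactivated diacetate; no stereocentre is formed.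

**Step 3**
Reactants: 3 3′-(mesityliodonio)genkwanin-4′-olate; 4 acacetin
Product: 6 putraflavone, via O7-bound diaryl-λ3-iodane 5 (not isolated)
Conditions: 4 (2.0 equiv), CF3CH2OH, 50 °C, dark, 16 h, no base, no metal
Reagents that add atoms: none
Why: Proposed new method: 3 is an aromatic enolonium (2-oxidophenyl cation) equivalent, so C3′ becomes the electrophile for the natively nucleophilic C8 of 4; the vinylogous-acid 7-OH of 4 protonates the phenoxide of 3 and binds iodine through O7 to give T-shaped λ3-iodane 5, which undergoes [2,3]-type ligand coupling from O7 onto the adjacent C8 (the C7–C8 bond has the higher π-bond order, the bias that sends Claisen rearrangements of 7-allyloxy-5-hydroxyflavones and Mannich reactions of 5,7-dihydroxyflavones to C8), expelling iodomesitylene before the dienone tautomerises to the biaryl; the closest known reaction type is the metal-free C-arylation of β-dicarbonyl enolates and 2-naphtholates by diaryliodonium salts (Beringer-type ligand coupling), in which carbon nucleophiles take the less hindered aryl and leave mesityl on iodine; no stereocentre is formed and the new axis is not configurationally defined.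

**Compound list**
1 | apigenin, 5,7-dihydroxy-2-(4-hydroxyphenyl)-4H-chromen-4-one | Oc1ccc(cc1)-c1cc(=O)c2c(O)cc(O)cc2o1 | starting material
2 | genkwanin, 5-hydroxy-2-(4-hydroxyphenyl)-7-methoxy-4H-chromen-4-one | COc1cc(O)c2c(=O)cc(-c3ccc(O)cc3)oc2c1 | intermediate
3 | 3′-(mesityliodonio)genkwanin-4′-olate, inner salt: 4-(5-hydroxy-7-methoxy-4-oxo-4H-chromen-2-yl)-2-[(2,4,6-trimethylphenyl)iodonio]phenolate | COc1cc(O)c2c(=O)cc(-c3ccc([O-])c([I+]c4c(C)cc(C)cc4C)c3)oc2c1 | intermediate
4 | acacetin, 5,7-dihydroxy-2-(4-methoxyphenyl)-4H-chromen-4-one | COc1ccc(cc1)-c1cc(=O)c2c(O)cc(O)cc2o1 | starting material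
5 | O7-bound diaryl-λ3-iodane: iodine carries mesityl, C3′ of genkwanin (4′-OH protonated) and O7 of acacetin | Cc1cc(C)c(c(C)c1)I(Oc1cc(O)c2c(=O)cc(oc2c1)-c1ccc(OC)cc1)c1cc(ccc1O)-c1cc(=O)c2c(O)cc(OC)cc2o1 | intermediate
6 | putraflavone, 8-[2-hydroxy-5-(5-hydroxy-7-methoxy-4-oxo-4H-chromen-2-yl)phenyl]-5,7-dihydroxy-2-(4-methoxyphenyl)-4H-chromen-4-one (achiral as drawn) | COc1ccc(-c2cc(=O)c3c(O)cc(O)c(-c4cc(-c5cc(=O)c6c(O)cc(OC)cc6o5)ccc4O)c3o2)cc1 | target

**Step count**
Total: 3 steps. Longest linear sequence: 3 steps (1 → 2 → 3 → 6); acacetin 4 enters in the last step.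

**Steps most likely to fail, with fallbacks**

Step 3 is the most likely to fail. The ambident 7-oxide may arylate at oxygen (giving the ether-linked biflavone) or at C6, mesityl may transfer, or 3 may undergo its thermal iodine-to-oxygen aryl shift before coupling. The fallback fixes the carbon nucleophile in advance and closes the bond by Suzuki–Miyaura coupling. It sets out from acacetin 4 and comes back at putraflavone 6. Acacetin 4 is protected with MOMCl and NaH in DMF as 5,7-bis(methoxymethoxy)-4′-methoxyflavone F1. This is iodinated with NIS in DMF, where 5,7-dialkoxyflavones react at C8, to give 8-iodo-5,7-bis(methoxymethoxy)-4′-methoxyflavone F2. Borylation with B2pin2, PdCl2(dppf) and KOAc in dioxane at 90 °C gives the 8-pinacolboronate F3. This is coupled with inner salt 3 as the aryl electrophile (Pd(OAc)2, SPhos, K3PO4, dioxane/H2O, 60 °C, iodomesitylene lost) to give 5″,7″-bis-O-(methoxymethyl)putraflavone F4. HCl in MeOH at 50 °C removes the MOM groups and returns 6.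

Step 2 is next. Iodanylation may be unselective, or the inner salt may not separate cleanly. The fallback makes the carbon–iodine bond at the monovalent stage and oxidises iodine afterwards. It sets out from genkwanin 2 and comes back at inner salt 3. Genkwanin 2 is iodinated ortho to the phenoxide (I2, NaHCO3, THF/H2O, 0 °C) to 3′-iodogenkwanin F5. Acetylation at O4′ (Ac2O, pyridine, 0 °C, chelated 5-OH left free) gives 4′-O-acetyl-3′-iodogenkwanin F6. One-pot oxidation and arylation (mCPBA, TsOH·H2O, excess mesitylene, CH2Cl2/CF3CH2OH, 25 °C) gives the (2-acetoxyaryl)(mesityl)iodonium tosylate F7. K2CO3 in MeOH at 0 °C removes the acetyl group and the tosylate counter-ion and returns 3.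

Step 1 is the least risky of the three. The 4′-O-methyl and 7,4′-di-O-methyl by-products may make isolation poor. The fallback differentiates the hydroxyls by acylation instead of by acidity. It sets out from apigenin 1 and comes back at genkwanin 2. Apigenin 1 is peracetylated (Ac2O, pyridine) to apigenin 5,7,4′-triacetate F8. The most labile 7-acetate is removed (PhSH, imidazole, NMP, 0 °C) to give apigenin 5,4′-diacetate F9. The free 7-OH is methylated (MeI, K2CO3, acetone, 25 °C) to genkwanin 5,4′-diacetate F10. Methanolysis (K2CO3, MeOH, 25 °C) returns 2.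

**Further compounds**
F1 | step 3 | 5,7-bis(methoxymethoxy)-2-(4-methoxyphenyl)-4H-chromen-4-one | COCOc1cc(OCOC)c2c(=O)cc(-c3ccc(OC)cc3)oc2c1
F2 | step 3 | 8-iodo-5,7-bis(methoxymethoxy)-2-(4-methoxyphenyl)-4H-chromen-4-one | COCOc1cc(OCOC)c2c(=O)cc(-c3ccc(OC)cc3)oc2c1I
F3 | step 3 | 5,7-bis(methoxymethoxy)-2-(4-methoxyphenyl)-8-(4,4,5,5-tetramethyl-1,3,2-dioxaborolan-2-yl)-4H-chromen-4-one | COCOc1cc(OCOC)c2c(=O)cc(-c3ccc(OC)cc3)oc2c1B1OC(C)(C)C(C)(C)O1
F4 | step 3 | 5″,7″-bis-O-(methoxymethyl)putraflavone | COCOc1cc(OCOC)c2c(=O)cc(-c3ccc(OC)cc3)oc2c1-c1cc(ccc1O)-c1cc(=O)c2c(O)cc(OC)cc2o1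
F5 | step 2 | 3′-iodogenkwanin, 5-hydroxy-2-(4-hydroxy-3-iodophenyl)-7-methoxy-4H-chromen-4-one | COc1cc(O)c2c(=O)cc(-c3ccc(O)c(I)c3)oc2c1
F6 | step 2 | 4′-O-acetyl-3′-iodogenkwanin | COc1cc(O)c2c(=O)cc(-c3ccc(OC(C)=O)c(I)c3)oc2c1
F7 | step 2 | [2-acetoxy-5-(5-hydroxy-7-methoxy-4-oxo-4H-chromen-2-yl)phenyl](2,4,6-trimethylphenyl)iodonium 4-methylbenzenesulfonate | COc1cc(O)c2c(=O)cc(-c3ccc(OC(C)=O)c([I+]c4c(C)cc(C)cc4C)c3)oc2c1.Cc1ccc(cc1)S(=O)(=O)[O-]
F8 | step 1 | apigenin 5,7,4′-triacetate | CC(=O)Oc1ccc(cc1)-c1cc(=O)c2c(OC(C)=O)cc(OC(C)=O)cc2o1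
F9 | step 1 | apigenin 5,4′-diacetate (7-OH free) | CC(=O)Oc1ccc(cc1)-c1cc(=O)c2c(OC(C)=O)cc(O)cc2o1
F10 | step 1 | genkwanin 5,4′-diacetate | COc1cc(OC(C)=O)c2c(=O)cc(-c3ccc(OC(C)=O)cc3)oc2c1
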